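Its constants are invented; the rest is arithmetic.

Setting the two rate constants side by side misleads here: 0.45 /M/h reads above 0.43 /h, yet in the fresh mixture rings form faster than links. The constants carry different units, and they become comparable once a level of second end groups stands beside the first.

| flask | first end groups | second end groups | remark | time |
|---|---|---|---|---|
| dawn | 0.80 M | 0.800 M | one stirred flow tank at steady state, fed with the mixture as stated, mean residence time 40.0 h |  |
| winter | 0.80 M | 0.800 M | a closed flask charged with all of it at once and left for 8.0 h | 8.0 h |
| dusk | 0.80 M | 0.800 M (fed, over 4.00 h) | all but second end groups at the start; second end groups goes in evenly over 4.00 h, the run ends at 8.0 h | 8.0 h |
| summer | 0.80 M | 0.800 M | one stirred flow tank at steady state, fed with the mixture as stated, mean residence time 8.0 h |  |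

    first end groups + second end groups → links (k1 = 0.45 /M/h)
    first end groups + second end groups → rings, rate k2*[first end groups] as long as [second end groups] is above zero (k2 = 0.43 /h)
    2 first end groups → homo dimer (k3 = 0.10 /M/h)

1. the set-up with the highest share of links in all that became links or rings, at the outlet or at the end ("none" if the first two lie within 2 percentage points) (dawn / winter / dusk / summer / none)
2. share of links in all that became links or rings, at the outlet or at the end, dawn
3. share of links in all that became links or rings, at the outlet or at the end, winter
4. share of links in all that became links or rings, at the outlet or at the end, dusk
5. share of links in all that became links or rings, at the outlet or at the end, summer

- in percentages every species weighs as the first end groups in it: one homo dimer counts as two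
- a doubled species enters its step squared and goes two at a time
- the stated concentrations are those of everything mixed, before any reaction; amounts are the same in each set-up
- the feed brings no volume worth counting
- run time (winter): 8.0 h

Let b be the fraction of the charge of second end groups still left. First end groups cancel from the ratio of the link and ring rates, so this ratio, the selectivity factor, is b divided by the crossover fraction, the fraction left at which links and rings form equally fast: 1.19. At any moment the share of links is b over b plus this crossover. The full charge gives 45.7%, and a lower b gives less.

A stirred tank sits at a single b, below the charge, and its share is this expression at that level. In dusk the ring step starts at 0.344 M/h against a feed of 0.200 M/h, so b starts out held down. The closed flask of winter sweeps down from the full charge, so winter should lead.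

For winter, the ring step alone leaves at most 3.21% of the first end groups, so nearly all react. At the start homo dimer takes up 0.203 first end groups for each one going to links or rings, and this ratio falls toward zero as first end groups go. Taking half of that figure leaves a winter b of 0.101. As b falls, the logarithm of b plus crossover falls evenly, so rings come to the crossover times ln((1 + crossover)/(end b + crossover)), or 0.629 of the charge. Links are then 0.269, a share of 30.0%.

The forecast names winter, with 5.4% for dawn, 30.3% for winter, 5.8% for dusk and 16.3% for summer, holding that “whichever set-up keeps those groups most concentrated wins”.

The flask gives winter as the highest, at 30.3% against the 30.0% reckoned above, with dawn at 5.41%, dusk at 5.58% and summer at 16.3%. The summer tank holds second end groups at 0.185 M, a b of 0.232. Set against the crossover of 1.19, that level gives summer a share of links of 16.3%.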